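**Retrosynthetic overview**
- The target comes from its 4'-O-triisopropylsilyl ether by fluoride cleavage (last step).
- Rings C and A are closed in one flask from an acyclic δ-hydroxy-3,5,7-trioxo tert-butyl ester. The C2 carbinol oxygen first closes ring C on C8a (loss of water). The tert-butyl β-keto ester end then becomes an α-oxoketene that closes ring A through the C4a–C5 bond.
- The open chain is made by one polyanion Claisen (C8–C8a) between the dianion of a lavandulyl acetoacetate and a δ-hydroxy-β-keto ester.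
- C2 (S) is set by a catalytic asymmetric vinylogous Mukaiyama aldol on the aryl aldehyde. The lavandulyl centre is set by an Evans deconjugative prenylation and carried in as (S)-lavandulyl iodide.
- Ring order: ring B is bought, then ring C, then ring A, the last two in the same operation.

Assumption: open-chain precursors carry the flavanone atom labels (O1, C2, C3, C4, C4a, C5–C8, C8a).
Assumption: metal enolates and other deprotonated forms of numbered compounds are not numbered separately; LiN(iPr)2, NaN(SiMe3)2 and n-BuLi are used as commercial solutions.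

**Route**

Step 1
Reactants: 1 4-hydroxy-2-methoxybenzaldehyde; 2 chlorotri(propan-2-yl)silane
Product: 3 2-methoxy-4-[(triisopropylsilyl)oxy]benzaldehyde
Conditions: 2 (1.1 equiv), imidazole (2 equiv), DMF, 23 °C
Reagents that add atoms: 2 chlorotri(propan-2-yl)silane, CC(C)[Si](Cl)(C(C)C)C(C)C
Why: Imidazole-promoted O-silylation masks the acidic phenol for the Lewis-acid aldol and the polyanion chemistry and stays fluoride-labile for the end.

Step 2
Reactants: 3 2-methoxy-4-[(triisopropylsilyl)oxy]benzaldehyde; 4 1-methoxy-1,3-bis(trimethylsilyloxy)buta-1,3-diene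
Product: 6 methyl (5S)-5-hydroxy-5-{2-methoxy-4-[(triisopropylsilyl)oxy]phenyl}-3-oxopentanoate, via bis-silyl aldol adduct 5 (not isolated)
Conditions: Ti(OiPr)4 (10 mol%), (S)-BINOL (10 mol%), 4 Å MS, THF, −78 → 23 °C; then CF3CO2H, −78 °C
Reagents that add atoms: 4 1-methoxy-1,3-bis(trimethylsilyloxy)buta-1,3-diene, COC(O[Si](C)(C)C)=CC(=C)O[Si](C)(C)C
Why: Catalytic enantioselective vinylogous Mukaiyama aldol in which the (S)-BINOL/Ti(OiPr)4 complex is expected, by analogy with BINOL-titanium allylation and acetate aldol, to deliver the diene terminus to the Si face of the aldehyde, setting the future C2 as S before acid removes both trimethylsilyl groups.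

Step 3
Reactants: 7 (4S)-4-benzyl-1,3-oxazolidin-2-one; 8 3-methylbut-2-enoyl chloride
Product: 9 (4S)-4-benzyl-3-(3-methylbut-2-enoyl)-1,3-oxazolidin-2-one
Conditions: n-BuLi, THF, −78 °C; then 8, −78 → 0 °C
Reagents that add atoms: 8 3-methylbut-2-enoyl chloride, CC(C)=CC(Cl)=O
Why: Standard N-acylation of the lithiated Evans oxazolidinone by an acid chloride.

Step 4
Reactants: 9 (4S)-4-benzyl-3-(3-methylbut-2-enoyl)-1,3-oxazolidin-2-one; 10 1-bromo-3-methylbut-2-ene
Product: 11 (4S)-4-benzyl-3-[(2S)-5-methyl-2-(prop-1-en-2-yl)hex-4-enoyl]-1,3-oxazolidin-2-one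
Conditions: NaN(SiMe3)2 (1.2 equiv), THF, −78 °C; then 10 (3 equiv), −78 → −40 °C
Reagents that add atoms: 10 1-bromo-3-methylbut-2-ene, CC(C)=CCBr
Why: Evans deconjugative α-alkylation, in which γ-deprotonation gives the chelated Z-dienolate that is prenylated at the α-carbon anti to the benzyl group, creating the isopropenyl group and the (2S) centre that becomes the (R)-lavandulyl centre of the target.

Step 5
Reactants: 11 (4S)-4-benzyl-3-[(2S)-5-methyl-2-(prop-1-en-2-yl)hex-4-enoyl]-1,3-oxazolidin-2-one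
Product: 12 (2S)-5-methyl-2-(prop-1-en-2-yl)hex-4-en-1-ol [(S)-lavandulol]
Conditions: LiBH4, H2O (1.1 equiv), Et2O, 0 °C
Reagents that add atoms: none
Why: Reductive cleavage of the N-acyl oxazolidinone by borohydride gives the primary alcohol without touching the β,γ-alkene or the stereocentre and returns the auxiliary.

Step 6
Reactants: 12 (2S)-5-methyl-2-(prop-1-en-2-yl)hex-4-en-1-ol; 13 iodine
Product: 14 (3S)-3-(iodomethyl)-2,6-dimethylhepta-1,5-diene [(S)-lavandulyl iodide]
Conditions: I2, PPh3, imidazole, CH2Cl2, 0 → 23 °C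
Reagents that add atoms: 13 iodine, II
Why: Appel-type iodination displaces the activated primary oxygen by SN2 at CH2, so the neighbouring stereocentre is not involved.

Step 7
Reactants: 14 (3S)-3-(iodomethyl)-2,6-dimethylhepta-1,5-diene; 15 tert-butyl 3-oxobutanoate
Product: 16 tert-butyl (4R)-2-acetyl-7-methyl-4-(prop-1-en-2-yl)oct-6-enoate (about 1:1 at C2)
Conditions: 15 (1.5 equiv), NaH (1.4 equiv), THF/DMF 4:1, 0 °C; then 14, 60 °C
Reagents that add atoms: 15 tert-butyl 3-oxobutanoate, CC(=O)CC(=O)OC(C)(C)C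
Why: Acetoacetic ester C-alkylation (SN2 of the soft enolate on the primary iodide, excess 15 suppressing dialkylation); the new α-centre is an inconsequential epimer mixture because it becomes aromatic C6.

Step 8
Reactants: 16 tert-butyl (4R)-2-acetyl-7-methyl-4-(prop-1-en-2-yl)oct-6-enoate; 6 methyl (5S)-5-hydroxy-5-{2-methoxy-4-[(triisopropylsilyl)oxy]phenyl}-3-oxopentanoate
Product: 17 tert-butyl (9S)-9-hydroxy-9-{2-methoxy-4-[(triisopropylsilyl)oxy]phenyl}-2-[(2R)-5-methyl-2-(prop-1-en-2-yl)hex-4-en-1-yl]-3,5,7-trioxononanoate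
Conditions: 16 (2.5 equiv), LiN(iPr)2 (5.1 equiv), THF, 0 °C; add 6 pre-treated with LiN(iPr)2 (2.0 equiv) at −78 °C; −78 → 23 °C; AcOH, −78 °C (excess 16 recovered)
Reagents that add atoms: none
Why: Huckin–Weiler/Harris-type polyanion Claisen in which the γ-carbanion of the dianion of 16 acylates the methyl ester of doubly deprotonated 6, forming C8–C8a without touching either stereocentre; the hindered tert-butyl ester of 16 cannot self-condense and the fully ionised product can neither cyclise nor retro-aldolise.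

Step 9
Reactants: 17 tert-butyl (9S)-9-hydroxy-9-{2-methoxy-4-[(triisopropylsilyl)oxy]phenyl}-2-[(2R)-5-methyl-2-(prop-1-en-2-yl)hex-4-en-1-yl]-3,5,7-trioxononanoate
Product: 20 (2S)-5,7-dihydroxy-2-{2-methoxy-4-[(triisopropylsilyl)oxy]phenyl}-6-[(2R)-5-methyl-2-(prop-1-en-2-yl)hex-4-en-1-yl]-2,3-dihydro-4H-chromen-4-one, via dihydropyranone tert-butyl ester 18 (not isolated), via acylketene 19 (not isolated)
Conditions: pyridinium p-toluenesulfonate (0.2 equiv), 4 Å MS, PhMe (0.01 M), 60 °C; then 110 °C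
Reagents that add atoms: none
Why: Proposed new method: at 60 °C the C2 hydroxyl adds to the C8a carbonyl and water is lost (known acid-catalysed cyclodehydration of δ-hydroxy-β-diketones to 2,3-dihydro-4H-pyran-4-ones), which closes ring C with retention at C2 and removes the enol oxygen that would otherwise give a pyrone; at 110 °C the α-substituted tert-butyl β-keto ester expels tert-butanol to an α-oxoketene (known tert-butyl acetoacetate thermolysis), whose ketene carbon is captured by the nucleophilic vinylogous-ester carbon C4a in a 6π-electrocyclisation of the dienylketene tautomer (closest precedents: the final stage of the Danheiser benzannulation and the Claisen-type cyclisation of 3,5,7-triketo esters to acylphloroglucinols), and tautomerisation gives aromatic ring A with the lavandulyl group necessarily at C6 because O1 is the carbinol oxygen.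

Step 10
Reactants: 20 (2S)-5,7-dihydroxy-2-{2-methoxy-4-[(triisopropylsilyl)oxy]phenyl}-6-[(2R)-5-methyl-2-(prop-1-en-2-yl)hex-4-en-1-yl]-2,3-dihydro-4H-chromen-4-one
Product: 21 (2S)-5,7-dihydroxy-2-(4-hydroxy-2-methoxyphenyl)-6-[(2R)-5-methyl-2-(prop-1-en-2-yl)hex-4-en-1-yl]-2,3-dihydro-4H-chromen-4-one (CNP0102823.2)
Conditions: Bu4NF (1.1 equiv), AcOH (1.5 equiv), THF, 0 °C
Reagents that add atoms: none
Why: Fluoride cleavage of the aryl silyl ether, buffered with acetic acid so that the base-sensitive flavanone is not ring-opened and C2 is not racemised.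

**Compound list**
1 | 4-hydroxy-2-methoxybenzaldehyde | COc1cc(O)ccc1C=O | starting material
2 | chlorotri(propan-2-yl)silane | CC(C)[Si](Cl)(C(C)C)C(C)C | starting material
3 | 2-methoxy-4-[(triisopropylsilyl)oxy]benzaldehyde | COc1cc(O[Si](C(C)C)(C(C)C)C(C)C)ccc1C=O | intermediate
4 | 1-methoxy-1,3-bis(trimethylsilyloxy)buta-1,3-diene (E/Z as supplied) | COC(O[Si](C)(C)C)=CC(=C)O[Si](C)(C)C | starting material
5 | methyl (2Z,5S)-5-{2-methoxy-4-[(triisopropylsilyl)oxy]phenyl}-3,5-bis[(trimethylsilyl)oxy]pent-2-enoate | COC(=O)/C=C(\O[Si](C)(C)C)C[C@@H](c1ccc(O[Si](C(C)C)(C(C)C)C(C)C)cc1OC)O[Si](C)(C)C | intermediate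
6 | methyl (5S)-5-hydroxy-5-{2-methoxy-4-[(triisopropylsilyl)oxy]phenyl}-3-oxopentanoate | COC(=O)CC(=O)C[C@@H](c1ccc(O[Si](C(C)C)(C(C)C)C(C)C)cc1OC)O | intermediate
7 | (4S)-4-benzyl-1,3-oxazolidin-2-one | O=C1N[C@@H](Cc2ccccc2)CO1 | starting material
8 | 3-methylbut-2-enoyl chloride | CC(C)=CC(Cl)=O | starting material
9 | (4S)-4-benzyl-3-(3-methylbut-2-enoyl)-1,3-oxazolidin-2-one | CC(C)=CC(=O)N1[C@@H](Cc2ccccc2)COC1=O | intermediate
10 | 1-bromo-3-methylbut-2-ene | CC(C)=CCBr | starting material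
11 | (4S)-4-benzyl-3-[(2S)-5-methyl-2-(prop-1-en-2-yl)hex-4-enoyl]-1,3-oxazolidin-2-one | C=C(C)[C@H](CC=C(C)C)C(=O)N1[C@@H](Cc2ccccc2)COC1=O | intermediate
12 | (2S)-5-methyl-2-(prop-1-en-2-yl)hex-4-en-1-ol | C=C(C)[C@H](CC=C(C)C)CO | intermediate
13 | iodine | II | starting material
14 | (3S)-3-(iodomethyl)-2,6-dimethylhepta-1,5-diene | C=C(C)[C@H](CC=C(C)C)CI | intermediate
15 | tert-butyl 3-oxobutanoate | CC(=O)CC(=O)OC(C)(C)C | starting material
16 | tert-butyl (4R)-2-acetyl-7-methyl-4-(prop-1-en-2-yl)oct-6-enoate (C2 epimers) | C=C(C)[C@H](CC=C(C)C)CC(C(C)=O)C(=O)OC(C)(C)C | intermediate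
17 | tert-butyl (9S)-9-hydroxy-9-{2-methoxy-4-[(triisopropylsilyl)oxy]phenyl}-2-[(2R)-5-methyl-2-(prop-1-en-2-yl)hex-4-en-1-yl]-3,5,7-trioxononanoate (C2 epimers) | C=C(C)[C@H](CC=C(C)C)CC(C(=O)OC(C)(C)C)C(=O)CC(=O)CC(=O)C[C@@H](c1ccc(O[Si](C(C)C)(C(C)C)C(C)C)cc1OC)O | intermediate
18 | tert-butyl 4-[(2S)-2-{2-methoxy-4-[(triisopropylsilyl)oxy]phenyl}-4-oxo-3,4-dihydro-2H-pyran-6-yl]-2-[(2R)-5-methyl-2-(prop-1-en-2-yl)hex-4-en-1-yl]-3-oxobutanoate | C=C(C)[C@H](CC=C(C)C)CC(C(=O)OC(C)(C)C)C(=O)CC1=CC(=O)C[C@@H](c2ccc(O[Si](C(C)C)(C(C)C)C(C)C)cc2OC)O1 | intermediate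
19 | 4-[(2S)-2-{2-methoxy-4-[(triisopropylsilyl)oxy]phenyl}-4-oxo-3,4-dihydro-2H-pyran-6-yl]-2-[(2R)-5-methyl-2-(prop-1-en-2-yl)hex-4-en-1-yl]but-1-ene-1,3-dione | C=C(C)[C@H](CC=C(C)C)CC(=C=O)C(=O)CC1=CC(=O)C[C@@H](c2ccc(O[Si](C(C)C)(C(C)C)C(C)C)cc2OC)O1 | intermediate
20 | (2S)-5,7-dihydroxy-2-{2-methoxy-4-[(triisopropylsilyl)oxy]phenyl}-6-[(2R)-5-methyl-2-(prop-1-en-2-yl)hex-4-en-1-yl]-2,3-dihydro-4H-chromen-4-one | C=C(C)[C@H](CC=C(C)C)Cc1c(O)cc2c(c1O)C(=O)C[C@@H](c1ccc(O[Si](C(C)C)(C(C)C)C(C)C)cc1OC)O2 | intermediate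
21 | (2S)-5,7-dihydroxy-2-(4-hydroxy-2-methoxyphenyl)-6-[(2R)-5-methyl-2-(prop-1-en-2-yl)hex-4-en-1-yl]-2,3-dihydro-4H-chromen-4-one | C=C(C)[C@H](CC=C(C)C)Cc1c(O)cc2c(c1O)C(=O)C[C@@H](c1ccc(O)cc1OC)O2 | target

**Step count and risks**

Total step count: 10. Longest linear sequence: 8 steps (steps 3 to 10, from 7 to 21); the aryl branch is 5 steps (1, 2, 8, 9, 10).

Most likely to fail, first: step 9. The α-substituted tert-butyl β-keto ester may lose tert-butanol too slowly at 110 °C. The electron-rich benzylic C2–O bond may ionise under acid and heat. If the ketene forms before ring C is closed, O-acylation gives a 4-hydroxy-2-pyrone. The fallback activates the acyl end as a thioester at 23 °C and closes the two rings in separate steps. It sets out from iodide 14, which alkylates S-tert-butyl 3-oxobutanethioate (NaH, THF/DMF, 60 °C) to S-tert-butyl (4R)-2-acetyl-7-methyl-4-(prop-1-en-2-yl)oct-6-enethioate F5. The dianion of F5 is acylated by doubly deprotonated 6, as in step 8, to give S-tert-butyl (9S)-9-hydroxy-9-{2-methoxy-4-[(triisopropylsilyl)oxy]phenyl}-2-[(2R)-5-methyl-2-(prop-1-en-2-yl)hex-4-en-1-yl]-3,5,7-trioxononanethioate F6. Pyridinium p-toluenesulfonate and 4 Å MS at 40 °C close ring C to S-tert-butyl 4-[(2S)-2-{2-methoxy-4-[(triisopropylsilyl)oxy]phenyl}-4-oxo-3,4-dihydro-2H-pyran-6-yl]-2-[(2R)-5-methyl-2-(prop-1-en-2-yl)hex-4-en-1-yl]-3-oxobutanethioate F7, which is isolated. AgOCOCF3 (1.2 equiv) and Na2HPO4 in THF at 23 °C then turn the thioester into the acylating species and C4a closes ring A, so the sequence comes back to the route at 20.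

Second: step 8. The ester of 6 is conjugated to its own enolate and is a sluggish electrophile, so conversion may be low even with excess dianion. The fallback moves the Claisen to the C4–C4a bond, where the electrophile carries no enolised carbonyl; it sets out from 16 and from aldehyde 3. The dianion of 16 is acetylated with N-methoxy-N-methylacetamide to tert-butyl 2-[(2R)-5-methyl-2-(prop-1-en-2-yl)hex-4-en-1-yl]-3,5-dioxohexanoate F3. Aldehyde 3 undergoes an (S)-BINOL/Ti(OiPr)4-catalysed acetate Mukaiyama aldol with 1-(tert-butylthio)-1-(trimethylsilyloxy)ethene to S-tert-butyl (3S)-3-hydroxy-3-{2-methoxy-4-[(triisopropylsilyl)oxy]phenyl}propanethioate F4. The trianion of F3 (LiN(iPr)2, 3.3 equiv) is acylated at its terminal methyl by the lithium alkoxide of F4, and acidification returns to the route at 17.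

Third: step 2. The ortho-methoxy, strongly electron-rich aldehyde may react slowly or with eroded enantioselectivity, and the facial sense is assigned by analogy only. The fallback sets the carbinol by ketone hydrogenation instead of aldol and sets out from 3. NbCl5-catalysed Roskamp homologation with methyl diazoacetate gives methyl 3-{2-methoxy-4-[(triisopropylsilyl)oxy]phenyl}-3-oxopropanoate F1. Hydrogenation with RuCl2[(R)-BINAP] (H2, MeOH) gives methyl (3S)-3-hydroxy-3-{2-methoxy-4-[(triisopropylsilyl)oxy]phenyl}propanoate F2, the S alcohol following the established sense for aryl β-keto esters. Crossed Claisen with LiCH2CO2Me (4 equiv, THF, −78 → −30 °C) comes back to the route at 6.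

Further compounds
F1 | step 2 | methyl 3-{2-methoxy-4-[(triisopropylsilyl)oxy]phenyl}-3-oxopropanoate | COC(=O)CC(=O)c1ccc(O[Si](C(C)C)(C(C)C)C(C)C)cc1OC
F2 | step 2 | methyl (3S)-3-hydroxy-3-{2-methoxy-4-[(triisopropylsilyl)oxy]phenyl}propanoate | COC(=O)C[C@@H](c1ccc(O[Si](C(C)C)(C(C)C)C(C)C)cc1OC)O
F3 | step 8 | tert-butyl 2-[(2R)-5-methyl-2-(prop-1-en-2-yl)hex-4-en-1-yl]-3,5-dioxohexanoate | C=C(C)[C@H](CC=C(C)C)CC(C(=O)OC(C)(C)C)C(=O)CC(C)=O
F4 | step 8 | S-tert-butyl (3S)-3-hydroxy-3-{2-methoxy-4-[(triisopropylsilyl)oxy]phenyl}propanethioate | CC(C)(C)SC(=O)C[C@@H](c1ccc(O[Si](C(C)C)(C(C)C)C(C)C)cc1OC)O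
F5 | step 9 | S-tert-butyl (4R)-2-acetyl-7-methyl-4-(prop-1-en-2-yl)oct-6-enethioate | C=C(C)[C@H](CC=C(C)C)CC(C(C)=O)C(=O)SC(C)(C)C
F6 | step 9 | S-tert-butyl (9S)-9-hydroxy-9-{2-methoxy-4-[(triisopropylsilyl)oxy]phenyl}-2-[(2R)-5-methyl-2-(prop-1-en-2-yl)hex-4-en-1-yl]-3,5,7-trioxononanethioate | C=C(C)[C@H](CC=C(C)C)CC(C(=O)SC(C)(C)C)C(=O)CC(=O)CC(=O)C[C@@H](c1ccc(O[Si](C(C)C)(C(C)C)C(C)C)cc1OC)O
F7 | step 9 | S-tert-butyl 4-[(2S)-2-{2-methoxy-4-[(triisopropylsilyl)oxy]phenyl}-4-oxo-3,4-dihydro-2H-pyran-6-yl]-2-[(2R)-5-methyl-2-(prop-1-en-2-yl)hex-4-en-1-yl]-3-oxobutanethioate | C=C(C)[C@H](CC=C(C)C)CC(C(=O)SC(C)(C)C)C(=O)CC1=CC(=O)C[C@@H](c2ccc(O[Si](C(C)C)(C(C)C)C(C)C)cc2OC)O1
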